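## The problem

2,3-Dehydrosilychristin (32) joins two units through a single C–C bond. C2' of a 3,5,7-trihydroxychromen-4-one (ring A fused to the pyranone ring C) is bonded to C5 of a trans-2-aryl-3-hydroxymethyl-2,3-dihydrobenzofuran, which carries a phenol at C7 and a 4-hydroxy-3-methoxyphenyl group at C2. The only stereocentres are C2 (R) and C3 (S) of the dihydrofuran. They are contiguous and trans, and trans is the thermodynamic arrangement, so C2 can set C3 for as long as C3 is α to a carbonyl group and epimerisable. C2 is a benzylic ether carbon para to a phenol oxygen: once that phenol is free, acid or base can ionise C2–O1 in a quinone-methide sense, which endangers the ring and C2 but not C3. Six hydroxyl groups must be masked or introduced late, the free 3-hydroxychromone is oxidised easily in base, and the methyl ether at C3'' rules out any late dealkylation of methyl ethers, so the last operations must be acidic or neutral. The feature that allows a late, convergent union is ring A: O1' sits on C8a', the carbonyl carbon C4' on the neighbouring C4a', and C4a' is flanked on its other side by the C5' oxygen. These two adjacent bonds, O1'–C8a' and C4a'–C4', are what an unsymmetrical 3,5-dialkoxybenzyne can take from the oxygen and the carbon of a carboxylate, with the C5' alkoxy group fixing the orientation.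

## Retrosynthesis

**Protecting groups and the C3'–O bond.** Target 32 is traced to its pentakis(methoxymethyl) ether 31. Acetal ethers are used on every hydroxyl because they survive fluoride, amines and dimethyldioxirane and leave under acid. Benzyl ethers would need hydrogenolysis next to the benzylic C2–O1 bond, and esters would need base, under which the free flavonol is oxidised. The C3' oxygen is removed next: 31 comes from flavone 29 by epoxidation (30) and acid-induced isomerisation. Introducing O3' last keeps C2'–C3'–C4' as a plain alkynyl carbonyl unit for the ring-forming events. The forward step must oxidise the C2'=C3' bond in preference to two electron-rich benzene rings.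

**O1'–C2' bond.** Flavone 29 is opened to the ortho-hydroxyaryl ynone 27. The ynone is already at the flavone oxidation level, whereas open-chain enone precursors with an oxygen next to the carbonyl-bearing carbon of ring A tend to close to five-membered rings under oxidative conditions. The closure must be 6-endo; passing through the amine adduct 28 secures this.

**O1'–C8a' and C4a'–C4' bonds (the strategic cut).** Ynone 27 is divided into alkynoic acid 24 and silyl triflate 8, the precursor of 3,5-bis(methoxymethoxy)benzyne 26. Both bonds to ring A form in one operation, and the phenol oxygen is delivered by the carboxylate itself (as its potassium salt 25). The neighbouring cuts are weaker. C-acylation of an electron-rich arene needs Lewis acids that the acetals and the C2–O1 bond would not tolerate. Addition of a metal acetylide to an ortho-hydroxy aryl aldehyde with re-oxidation costs two steps and makes one bond at a time. The chosen cut is shorter and fully convergent, and it is the one step without direct precedent. The simplification is large: 27 falls into a C6 unit available in four steps from a commodity triol and the chiral core acid. The forward reaction must add the carboxylate oxygen to the aryne carbon remote from the flanking alkoxy group, transfer the acyl group to the adjacent carbanion before that carbanion is protonated, and leave the triple bond alone.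

**Aryne precursor.** Triflate 8 is traced through silyl phenol 7 and silyl carbamate 6 to carbamate 3, phenol 2 and phloroglucinol 1. The C–Si bond is cut because that position lies between a carbamate and an acetal oxygen; the carbamate, the stronger of the two directing groups, steers metalation (through 4 and 5) there in preference to the position between the two acetals. Halogenation of 2 would not distinguish the ring positions. The price is a statistical bis-protection of 1.

**Alkynoic acid.** Acid 24 is cut at the carboxyl carbon to silyl alkyne 22 and at the aryl–alkynyl bond to bromide 21. Direct attachment of a preformed three-carbon alkynoic acid to 21 was set aside: an electron-rich aryl bromide needs heat, and under palladium and copper at that temperature such acids lose CO2. The forward steps ask only for a Sonogashira coupling and a fluoride-triggered carboxylation (through 23), both compatible with acetal ethers.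

**Oxidation level and protecting-group exchange.** Bromide 21 comes from triol 20 by one global acetalisation. Triol 20 comes from ester 19 by hydride, which reduces the ester and removes both pivalates at once. The pivalates are there because the step that makes 19 is acidic and oxidising, which acetal ethers would not survive.

**C3–C3a bond.** Ester 19 is traced to flavanone 17 by a ring contraction: the ring carbon attached to the carbonyl migrates to C3 (through enol ether 18) and the former carbonyl carbon becomes the ester. This turns a two-stereocentre problem into a one-stereocentre problem. C2 of 17 is carried over unchanged, and the trans C3 centre follows from the anti migration and from thermodynamics. A flavanone is far easier to obtain enantioenriched than a 2,3-disubstituted dihydrobenzofuran. The forward reaction must favour migration of the fused benzene ring over migration of the C2 aryl group, which is why that group carries an acyloxy and not an alkoxy substituent.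

**C2–aryl bond.** Flavanone 17 is cut between C2 and the guaiacyl ring to chromone 16 and boronic acid 11. This is the only step that introduces absolute configuration, and it is catalytic. Ring closure of an open-chain enone would give the same skeleton, but racemic and configurationally labile under its own conditions. The forward reaction must tolerate an aryl bromide and two aryl esters, which a divalent-palladium manifold does.

**Starting materials.** Chromone 16 is the pivalate of hydroxychromone 15, assembled from bromo ketone 13 and a one-carbon amide acetal through enaminone 14. Ketone 13 is the bromination product of 2',3'-dihydroxyacetophenone 12; bromination comes first because only the free 2'-hydroxyl directs to the required position. Boronic acid 11 comes from the commercial pinacol boronate 9 by acylation (10) and oxidative cleavage of the diol ester.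

## Roads not taken

**Alternative 1:** The C2–C3 bond of the dihydrofuran is cut. This leads back to aryl diazoacetate A1, in which the future C2 is the methylene carbon of a benzyl-type ether on the phenol oxygen.
- Forward key step: the dirhodium tetracarboxylate Rh2(S-PTTL)4 (divalent rhodium) decomposes A1, and the metal-bound carbene inserts into the benzylic C–H bond to close the five-membered ring. DBU then epimerises C3 to give trans ester A2.
- Merits: both stereocentres arise in one catalytic step from an achiral substrate. The reaction type is well established for this ester series, the conditions are neutral, and A2 carries the same C5 bromide and C3 ester as 19.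
- Weak points: A1 must be made from a trisubstituted arylacetic ester that is not commercial, by a diazo transfer, and needs a costly chiral catalyst. The base epimerisation runs on a β-aryloxy ester that can also eliminate. The step does nothing for the flavonol.
- Comparison: for the core alone this road is at least equal to steps 10 and 11 of the chosen plan, and probably better in stereochemical reliability, since those steps need two operations and depend on a migratory preference. The chosen plan sets against it a commercial acetophenone as the source of ring and oxygen pattern, no diazo chemistry, and a convergent union with ring A. After hydride reduction and desilylation A2 would converge on triol 20, so it is the natural reserve for the core.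

**Alternative 2:** The central benzene ring is dissected at C4–C5 and C6–C7, so that it is built last from bicyclic 3-alkoxyfuran A3 and methyl propiolate A4. A3 is a 2,3-dihydrofuro[3,4-b]furan whose furan carbons become C7, C7a, C3a and C4.
- Forward key step: cycloaddition across the furan α-carbons, followed in the same flask by cleavage of the oxygen bridge at C4 (assisted by the ring oxygen on C7a) and tautomerisation, gives phenol A5 with the ester at C5.
- Merits: the oxygenation pattern and the C5 carbon substituent are set without electrophilic substitution. The C7 hydroxyl emerges free and distinct from the others. An ester at C5 can be taken on to the alkyne.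
- Weak points: the step creates no stereocentre, so A3 must already hold the trans C2/C3 pair, and an enantioselective route to such an electron-rich, acid- and air-sensitive alkoxyfuran is a project of its own. The regiochemistry (ester at C5, not C6) rests only on polarisation by the alkoxy group. The ester needs several more steps to become an alkynoic acid.
- Comparison: this road is better at differentiating O7 from the start, where the chosen plan needs a pivalate-to-acetal exchange, and it avoids the 1,2-shift. It moves the stereochemical problem to a less accessible substrate and is longer. The chosen plan takes the whole benzene ring, with oxygen and bromine in place, from a commercial acetophenone.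

**Alternative 3:** The O1–C2 bond is cut, giving phenolic 1,3-diol A6, the reduced product of an auxiliary-controlled aldol reaction between an arylacetic acid unit and an aromatic aldehyde.
- Forward key step: BF3·OEt2 or catalytic HCl ionises the benzylic hydroxyl, which sits para to the free phenol, to para-quinone methide A7. The ortho phenol oxygen adds to C2 (5-exo-trig) and gives trans dihydrobenzofuran A8.
- Merits: the aldol chemistry is dependable and C3 is fixed by the auxiliary. The carbinol configuration does not matter because it is erased in A7. The trans ring is both the kinetic and the thermodynamic product, and the guaiacyl phenol and the primary alcohol need no protection.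
- Weak points: a stoichiometric auxiliary and a multi-step synthesis of the arylacetic acid partner are needed. A7 can also be intercepted intermolecularly. The benzyl ether at O7 must later be removed by hydrogenolysis, which has to spare an aryl bromide or an alkyne and the benzylic C2–O1 bond.
- Comparison: control of C3 is more predictable than in the ring contraction, and the closure exploits the very ionisation that the chosen plan must avoid in its last step. The chosen plan is catalytic in chirality, avoids hydrogenolysis, and spends its strategic step on joining the core to ring A, which none of the three alternatives addresses.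

Key step: step 16

Assumption: the (S)-configured pyridine–oxazoline ligand is taken to give the (2R)-flavanone in step 10, by analogy with its sense of induction on cyclic enones; if the sense is opposite, the equally available (R)-ligand is used.

Abbreviation in names: DBF = the (2R,3S)-2-[3-methoxy-4-(methoxymethoxy)phenyl]-7-(methoxymethoxy)-3-[(methoxymethoxy)methyl]-2,3-dihydro-1-benzofuran-5-yl group. Locants are unprimed for the dihydrobenzofuran, primed for the chromenone and double-primed for the guaiacyl ring.

## Route

Step 1
Reactants: 1 phloroglucinol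
Product: 2 3,5-bis(methoxymethoxy)phenol
Conditions: MOMCl (2 equiv), i-Pr2NEt, DMF, 0 °C to rt; chromatographic separation
Reagents that add atoms: chloromethyl methyl ether, COCCl
Why: O-alkylation with an α-chloro ether; the bis-ether of the symmetrical triol is obtained statistically and separated from the mono- and tris-ethers.

Step 2
Reactants: 2 3,5-bis(methoxymethoxy)phenol
Product: 3 3,5-bis(methoxymethoxy)phenyl N-isopropylcarbamate
Conditions: i-PrNCO, Et3N (cat.), CH2Cl2, rt
Reagents that add atoms: isopropyl isocyanate, CC(C)N=C=O
Why: Base-catalysed addition of the phenol to the isocyanate gives the N-monoalkyl carbamate, which directs metalation and is later removed under mild base.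

Step 3
Reactants: 3 3,5-bis(methoxymethoxy)phenyl N-isopropylcarbamate
Product: 6 3,5-bis(methoxymethoxy)-2-(trimethylsilyl)phenyl N-isopropylcarbamate, via N-silyl carbamate 4 (not isolated), via N-silyl ortho-silyl carbamate 5 (not isolated)
Conditions: TBSOTf, TMEDA, Et2O, 0 °C to rt; n-BuLi, TMEDA, −78 °C; Me3SiCl, −78 °C to rt; aq. NaHSO4
Reagents that add atoms: chlorotrimethylsilane, C[Si](C)(C)Cl
Why: Directed ortho-metalation of an aryl carbamate: N-silylation in the flask masks the N–H, the carbamate and the neighbouring acetal oxygen together direct lithiation to the carbon between them, Me3SiCl traps the anion and the N–Si bond is hydrolysed on work-up.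

Step 4
Reactants: 6 3,5-bis(methoxymethoxy)-2-(trimethylsilyl)phenyl N-isopropylcarbamate
Product: 8 3,5-bis(methoxymethoxy)-2-(trimethylsilyl)phenyl trifluoromethanesulfonate, via silyl phenol 7 (not isolated)
Conditions: Et2NH, DBU, MeCN, 40 °C; then PhNTf2, rt
Reagents that add atoms: N-phenylbis(trifluoromethanesulfonimide), O=S(=O)(N(c1ccccc1)S(=O)(=O)C(F)(F)F)C(F)(F)F
Why: E1cB cleavage of the N–H carbamate by DBU, with Et2NH scavenging the isocyanate, frees the phenol, which is triflated in the same pot; no acid touches the acetals or the C–Si bond.

Step 5
Reactants: 9 2-methoxy-4-(4,4,5,5-tetramethyl-1,3,2-dioxaborolan-2-yl)phenol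
Product: 10 2-methoxy-4-(4,4,5,5-tetramethyl-1,3,2-dioxaborolan-2-yl)phenyl pivalate
Conditions: PivCl, Et3N, DMAP (cat.), CH2Cl2, 0 °C to rt
Reagents that add atoms: pivaloyl chloride, CC(C)(C)C(=O)Cl
Why: Acylation of the phenol; the pivalate is stable to acid and oxidant and makes the aryl ring a poorer migrating group in step 11.

Step 6
Reactants: 10 2-methoxy-4-(4,4,5,5-tetramethyl-1,3,2-dioxaborolan-2-yl)phenyl pivalate
Product: 11 [3-methoxy-4-(pivaloyloxy)phenyl]boronic acid
Conditions: NaIO4, NH4OAc, acetone–H2O, rt
Reagents that add atoms: water, O
Why: Hydrolysis of the boronic ester is driven by periodate cleavage of the released diol, giving the free boronic acid that the conjugate addition requires.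

Step 7
Reactants: 12 2',3'-dihydroxyacetophenone
Product: 13 1-(5-bromo-2,3-dihydroxyphenyl)ethan-1-one
Conditions: Br2 (1.0 equiv), AcOH, 15 °C
Reagents that add atoms: bromine, BrBr
Why: Electrophilic aromatic bromination; C5' is para to the 2'-hydroxyl and meta to the acetyl group and is the most activated open position.

Step 8
Reactants: 13 1-(5-bromo-2,3-dihydroxyphenyl)ethan-1-one
Product: 15 6-bromo-8-hydroxy-4H-chromen-4-one, via enaminone 14 (not isolated)
Conditions: Me2NCH(OMe)2, PhMe, 90 °C; then conc. HCl, CH2Cl2, 40 °C
Reagents that add atoms: N,N-dimethylformamide dimethyl acetal, COC(OC)N(C)C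
Why: Amide-acetal chromone synthesis: the acetyl methyl group condenses to the enaminone, and acid closes the pyranone by addition of the 2'-hydroxyl and loss of dimethylamine.

Step 9
Reactants: 15 6-bromo-8-hydroxy-4H-chromen-4-one
Product: 16 6-bromo-4-oxo-4H-chromen-8-yl pivalate
Conditions: PivCl, Et3N, DMAP (cat.), CH2Cl2, 0 °C to rt
Reagents that add atoms: pivaloyl chloride, CC(C)(C)C(=O)Cl
Why: Acylation of the remaining phenol gives a group that withstands the aqueous conjugate addition and the acidic, oxidising ring contraction.

Step 10
Reactants: 16 6-bromo-4-oxo-4H-chromen-8-yl pivalate; 11 [3-methoxy-4-(pivaloyloxy)phenyl]boronic acid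
Product: 17 (2R)-6-bromo-2-[3-methoxy-4-(pivaloyloxy)phenyl]-4-oxochroman-8-yl pivalate
Conditions: Pd(OCOCF3)2 (5 mol%), (S)-4-tert-butyl-2-(pyridin-2-yl)-4,5-dihydrooxazole (6 mol%), NH4PF6 (30 mol%), H2O (5 equiv), ClCH2CH2Cl, 60 °C
Reagents that add atoms: none
Why: Palladium-catalysed asymmetric conjugate addition of an arylboronic acid to a chromone; the cycle stays at divalent palladium so the C–Br bond is not engaged, and the chiral ligand selects the enone face for aryl transfer and sets C2 as R.

Step 11
Reactants: 17 (2R)-6-bromo-2-[3-methoxy-4-(pivaloyloxy)phenyl]-4-oxochroman-8-yl pivalate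
Product: 19 methyl (2R,3R)-5-bromo-2-[3-methoxy-4-(pivaloyloxy)phenyl]-7-(pivaloyloxy)-2,3-dihydro-1-benzofuran-3-carboxylate, via methyl enol ether 18 (not isolated)
Conditions: PhI(OAc)2 (1.2 equiv), conc. H2SO4, HC(OMe)3, 0 °C to rt
Reagents that add atoms: trimethyl orthoformate, COC(OC)OC
Why: Hypervalent-iodine oxidative ring contraction of a flavanone: trivalent iodine attacks C3 of the enol ether anti to the C2 aryl group, the fused ring carbon shifts from the ketal carbon to C3 with loss of iodobenzene, and the dimethoxycarbenium ion collapses to the methyl ester. C2 is untouched and C3 emerges trans, which is also the thermodynamic arrangement α to the ester; the acyloxy groups disfavour the competing shift of the C2 aryl group.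

Step 12
Reactants: 19 methyl (2R,3R)-5-bromo-2-[3-methoxy-4-(pivaloyloxy)phenyl]-7-(pivaloyloxy)-2,3-dihydro-1-benzofuran-3-carboxylate
Product: 20 (2R,3S)-5-bromo-2-(4-hydroxy-3-methoxyphenyl)-3-(hydroxymethyl)-2,3-dihydro-1-benzofuran-7-ol
Conditions: LiAlH4, THF, 0 °C
Reagents that add atoms: none
Why: Hydride reduction turns the ester into the primary alcohol and cleaves both aryl pivalates in one operation; C3 is no longer epimerisable afterwards (the descriptor changes to S by priority only).

Step 13
Reactants: 20 (2R,3S)-5-bromo-2-(4-hydroxy-3-methoxyphenyl)-3-(hydroxymethyl)-2,3-dihydro-1-benzofuran-7-ol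
Product: 21 (2R,3S)-5-bromo-2-[3-methoxy-4-(methoxymethoxy)phenyl]-7-(methoxymethoxy)-3-[(methoxymethoxy)methyl]-2,3-dihydro-1-benzofuran
Conditions: MOMCl (6 equiv), i-Pr2NEt, CH2Cl2, 0 to 40 °C
Reagents that add atoms: chloromethyl methyl ether, COCCl
Why: Global acetal protection of the two phenols and the primary alcohol; all three must be inert to fluoride and unable to add to the aryne in step 16.

Step 14
Reactants: 21 (2R,3S)-5-bromo-2-[3-methoxy-4-(methoxymethoxy)phenyl]-7-(methoxymethoxy)-3-[(methoxymethoxy)methyl]-2,3-dihydro-1-benzofuran
Product: 22 (DBF-ethynyl)trimethylsilane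
Conditions: Me3SiC≡CH, Pd(PPh3)2Cl2 (5 mol%), CuI (10 mol%), Et3N, DMF, 80 °C, sealed tube
Reagents that add atoms: ethynyltrimethylsilane, C#C[Si](C)(C)C
Why: Sonogashira coupling of an electron-rich aryl bromide; the silyl alkyne is used because propiolic acid itself would decarboxylate at the temperature this bromide requires.

Step 15
Reactants: 22 (DBF-ethynyl)trimethylsilane
Product: 24 3-DBF-prop-2-ynoic acid, via cesium carboxylate 23 (not isolated)
Conditions: CsF, CO2 (1 atm), DMSO, rt; then 1 M HCl, 0 °C
Reagents that add atoms: carbon dioxide, O=C=O
Why: Fluoride-promoted desilylative carboxylation of an alkynylsilane: fluoride releases the acetylide from silicon, CO2 traps it as the cesium carboxylate, and brief cold acidification gives the acid, which is extracted free of fluoride salts and DMSO, without harming the acetals.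

Step 16
Reactants: 24 3-DBF-prop-2-ynoic acid; 8 3,5-bis(methoxymethoxy)-2-(trimethylsilyl)phenyl trifluoromethanesulfonate
Product: 27 1-[2-hydroxy-4,6-bis(methoxymethoxy)phenyl]-3-DBF-prop-2-yn-1-one, via potassium carboxylate 25 (not isolated), via 3,5-bis(methoxymethoxy)benzyne 26 (not isolated)
Conditions: K2CO3 (0.5 equiv), MeCN–H2O, rt, then evaporation and azeotropic drying (PhMe); 8 (1.3 equiv, slow addition), spray-dried KF (3 equiv), 18-crown-6 (3 equiv), THF, 50 °C; AcOH, 0 °C
Reagents that add atoms: none
Why: Proposed new method: fluoride attacks silicon of 8 and triflate leaves to give aryne 26; an oxygen of carboxylate 25 adds to C8a', the aryne carbon remote from the flanking acetal oxygen, and the aryl anion formed at C4a' adds to the neighbouring carboxyl carbon (4-exo-trig) to a benzoxete alkoxide that opens to the ortho-acyl phenoxide, a net insertion into the C–O bond. The closest known reaction type is the insertion of arynes into the C–O bond of aromatic carboxylic acids to give ortho-hydroxyaryl ketones, together with the aryne–salicylate annulation to xanthones; an alkynoic acid has not been shown in this role. No ring is retained, since the four-membered ring is transient, and no stereocentre is formed; C2 and C3 carry no hydrogen that is acidic under these conditions and stay as they are. Regioselectivity is needed and comes from the C5' alkoxy group, which distorts the aryne so that the nucleophile enters at C8a' and the charge develops at C4a', where the adjacent oxygen stabilises it inductively. Acyl transfer must outrun protonation of the aryl anion, which would stop at the aryl ester; the dry, preformed potassium salt, kept in solution in THF by 18-crown-6, leaves no acid proton in the flask, and an alkynyl carbonyl is more electrophilic than a benzoate carbonyl. Attack of the anion on the alkyne β-carbon would need a 6-endo-dig approach to a linear unit and is not expected to compete. KF with 18-crown-6 in THF is a standard fluoride source for silyl triflates and releases the aryne at or below 50 °C, which spares the alkynyl carboxylate from decarboxylation, and 8 is added slowly so that the product phenoxide does not capture a second aryne.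

Step 17
Reactants: 27 1-[2-hydroxy-4,6-bis(methoxymethoxy)phenyl]-3-DBF-prop-2-yn-1-one
Product: 29 2-DBF-5,7-bis(methoxymethoxy)-4H-chromen-4-one, via diethylamino enone 28 (not isolated)
Conditions: Et2NH, EtOH, rt to 50 °C
Reagents that add atoms: none
Why: Amine-mediated cyclisation of an ortho-hydroxyaryl ynone: conjugate addition of Et2NH gives the enaminone, in which the phenol oxygen displaces the amine at C2' by addition–elimination, a formal 6-endo closure that avoids the 5-exo path open to the bare phenoxide.

Step 18
Reactants: 29 2-DBF-5,7-bis(methoxymethoxy)-4H-chromen-4-one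
Product: 31 2-DBF-3-hydroxy-5,7-bis(methoxymethoxy)-4H-chromen-4-one, via 2',3'-epoxide 30 (not isolated)
Conditions: dimethyldioxirane (acetone solution), CH2Cl2, 0 °C; then p-TsOH (cat.), CH2Cl2, rt
Reagents that add atoms: dimethyldioxirane, CC1(C)OO1
Why: Dioxirane epoxidation of the enol-ether-like C2'=C3' bond of the flavone, then acid-catalysed opening at C2' and loss of the C3' proton to the 3-hydroxyflavone; the oxirane stereocentres are destroyed again, so their configuration is irrelevant.

Step 19
Reactants: 31 2-DBF-3-hydroxy-5,7-bis(methoxymethoxy)-4H-chromen-4-one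
Product: 32 2,3-dehydrosilychristin
Conditions: 3 M HCl, MeOH–THF, 50 °C
Reagents that add atoms: none
Why: Acid-catalysed acetal exchange of all five methoxymethyl ethers with methanol; the alkyl acetal on the C3 side chain is the slowest and sets the acid strength, which is kept no higher because the freed 4''-phenol makes C2–O1 ionisable, an event that leaves C3 intact and re-closes to the trans ring.

## Compound list

1 | phloroglucinol | Oc1cc(O)cc(O)c1 | starting material
2 | 3,5-bis(methoxymethoxy)phenol | COCOc1cc(O)cc(OCOC)c1 | intermediate
3 | 3,5-bis(methoxymethoxy)phenyl N-isopropylcarbamate | CC(C)NC(=O)Oc1cc(OCOC)cc(OCOC)c1 | intermediate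
4 | 3,5-bis(methoxymethoxy)phenyl N-(tert-butyldimethylsilyl)-N-isopropylcarbamate (formed in the flask) | CC(C)N(C(=O)Oc1cc(OCOC)cc(OCOC)c1)[Si](C)(C)C(C)(C)C | intermediate
5 | 3,5-bis(methoxymethoxy)-2-(trimethylsilyl)phenyl N-(tert-butyldimethylsilyl)-N-isopropylcarbamate (formed in the flask) | CC(C)N(C(=O)Oc1cc(OCOC)cc(OCOC)c1[Si](C)(C)C)[Si](C)(C)C(C)(C)C | intermediate
6 | 3,5-bis(methoxymethoxy)-2-(trimethylsilyl)phenyl N-isopropylcarbamate | CC(C)NC(=O)Oc1cc(OCOC)cc(OCOC)c1[Si](C)(C)C | intermediate
7 | 3,5-bis(methoxymethoxy)-2-(trimethylsilyl)phenol (formed in the flask) | COCOc1cc(O)c([Si](C)(C)C)c(OCOC)c1 | intermediate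
8 | 3,5-bis(methoxymethoxy)-2-(trimethylsilyl)phenyl trifluoromethanesulfonate | C[Si](C)(C)c1c(OCOC)cc(OCOC)cc1OS(=O)(=O)C(F)(F)F | intermediate
9 | 2-methoxy-4-(4,4,5,5-tetramethyl-1,3,2-dioxaborolan-2-yl)phenol | COc1cc(B2OC(C)(C)C(C)(C)O2)ccc1O | starting material
10 | 2-methoxy-4-(4,4,5,5-tetramethyl-1,3,2-dioxaborolan-2-yl)phenyl pivalate | COc1cc(B2OC(C)(C)C(C)(C)O2)ccc1OC(=O)C(C)(C)C | intermediate
11 | [3-methoxy-4-(pivaloyloxy)phenyl]boronic acid | COc1cc(B(O)O)ccc1OC(=O)C(C)(C)C | intermediate
12 | 2',3'-dihydroxyacetophenone | CC(=O)c1cccc(O)c1O | starting material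
13 | 1-(5-bromo-2,3-dihydroxyphenyl)ethan-1-one | CC(=O)c1cc(Br)cc(O)c1O | intermediate
14 | (E)-1-(5-bromo-2,3-dihydroxyphenyl)-3-(dimethylamino)prop-2-en-1-one (formed in the flask) | CN(C)/C=C/C(=O)c1cc(Br)cc(O)c1O | intermediate
15 | 6-bromo-8-hydroxy-4H-chromen-4-one | O=c1ccoc2c(O)cc(Br)cc12 | intermediate
16 | 6-bromo-4-oxo-4H-chromen-8-yl pivalate | CC(C)(C)C(=O)Oc1cc(Br)cc2c(=O)ccoc12 | intermediate
17 | (2R)-6-bromo-2-[3-methoxy-4-(pivaloyloxy)phenyl]-4-oxochroman-8-yl pivalate | COc1cc([C@@H]2Oc3c(OC(=O)C(C)(C)C)cc(Br)cc3C(=O)C2)ccc1OC(=O)C(C)(C)C | intermediate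
18 | (2R)-6-bromo-4-methoxy-2-[3-methoxy-4-(pivaloyloxy)phenyl]-2H-chromen-8-yl pivalate (formed in the flask) | COc1cc([C@@H]2Oc3c(OC(=O)C(C)(C)C)cc(Br)cc3C(OC)=C2)ccc1OC(=O)C(C)(C)C | intermediate
19 | methyl (2R,3R)-5-bromo-2-[3-methoxy-4-(pivaloyloxy)phenyl]-7-(pivaloyloxy)-2,3-dihydro-1-benzofuran-3-carboxylate (trans) | COc1cc([C@@H]2Oc3c(OC(=O)C(C)(C)C)cc(Br)cc3[C@H]2C(=O)OC)ccc1OC(=O)C(C)(C)C | intermediate
20 | (2R,3S)-5-bromo-2-(4-hydroxy-3-methoxyphenyl)-3-(hydroxymethyl)-2,3-dihydro-1-benzofuran-7-ol (trans) | COc1cc([C@@H]2Oc3c(O)cc(Br)cc3[C@H]2CO)ccc1O | intermediate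
21 | (2R,3S)-5-bromo-2-[3-methoxy-4-(methoxymethoxy)phenyl]-7-(methoxymethoxy)-3-[(methoxymethoxy)methyl]-2,3-dihydro-1-benzofuran (DBF bromide) | COc1cc([C@@H]2Oc3c(OCOC)cc(Br)cc3[C@H]2COCOC)ccc1OCOC | intermediate
22 | (DBF-ethynyl)trimethylsilane | COc1cc([C@@H]2Oc3c(OCOC)cc(C#C[Si](C)(C)C)cc3[C@H]2COCOC)ccc1OCOC | intermediate
23 | cesium 3-DBF-prop-2-ynoate (formed in the flask) | COc1cc([C@@H]2Oc3c(OCOC)cc(C#CC(=O)[O-])cc3[C@H]2COCOC)ccc1OCOC.[Cs+] | intermediate
24 | 3-DBF-prop-2-ynoic acid | COc1cc([C@@H]2Oc3c(OCOC)cc(C#CC(=O)O)cc3[C@H]2COCOC)ccc1OCOC | intermediate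
25 | potassium 3-DBF-prop-2-ynoate (formed in the flask) | COc1cc([C@@H]2Oc3c(OCOC)cc(C#CC(=O)[O-])cc3[C@H]2COCOC)ccc1OCOC.[K+] | intermediate
26 | 3,5-bis(methoxymethoxy)benzyne (formed in the flask) | COCOC1=CC(OCOC)=CC#C1 | intermediate
27 | 1-[2-hydroxy-4,6-bis(methoxymethoxy)phenyl]-3-DBF-prop-2-yn-1-one | COc1cc([C@@H]2Oc3c(OCOC)cc(C#CC(=O)c4c(O)cc(OCOC)cc4OCOC)cc3[C@H]2COCOC)ccc1OCOC | intermediate
28 | (E)-3-(diethylamino)-1-[2-hydroxy-4,6-bis(methoxymethoxy)phenyl]-3-DBF-prop-2-en-1-one (formed in the flask) | COc1cc([C@@H]2Oc3c(OCOC)cc(/C(N(CC)CC)=C\C(=O)c4c(O)cc(OCOC)cc4OCOC)cc3[C@H]2COCOC)ccc1OCOC | intermediate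
29 | 2-DBF-5,7-bis(methoxymethoxy)-4H-chromen-4-one | COc1cc([C@@H]2Oc3c(OCOC)cc(-c4cc(=O)c5c(OCOC)cc(OCOC)cc5o4)cc3[C@H]2COCOC)ccc1OCOC | intermediate
30 | 2-DBF-2,3-epoxy-5,7-bis(methoxymethoxy)chroman-4-one (cis-fused oxirane, both diastereomers relative to the core; formed in the flask) | COc1cc([C@@H]2Oc3c(OCOC)cc(C45OC4C(=O)c4c(OCOC)cc(OCOC)cc4O5)cc3[C@H]2COCOC)ccc1OCOC | intermediate
31 | 2-DBF-3-hydroxy-5,7-bis(methoxymethoxy)-4H-chromen-4-one | COc1cc([C@@H]2Oc3c(OCOC)cc(-c4oc5cc(OCOC)cc(OCOC)c5c(=O)c4O)cc3[C@H]2COCOC)ccc1OCOC | intermediate
32 | 2,3-dehydrosilychristin, 3,5,7-trihydroxy-2-[(2R,3S)-7-hydroxy-2-(4-hydroxy-3-methoxyphenyl)-3-(hydroxymethyl)-2,3-dihydro-1-benzofuran-5-yl]-4H-chromen-4-one | COc1cc([C@@H]2Oc3c(O)cc(-c4oc5cc(O)cc(O)c5c(=O)c4O)cc3[C@H]2CO)ccc1O | target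

## Step count and risks

Total: 19 steps. Longest linear sequence: 13 steps (12 to 32, steps 7 to 19). The aryne branch (steps 1 to 4) and the boronic acid branch (steps 5 and 6) are shorter.

**Step 16 (key step).** The most likely failure is protonation of the aryl anion before it reaches the carboxyl carbon, so that the sequence stops at O-arylation. Thermal loss of CO2 from 25 and further reaction of the product phenoxide (a second arylation or 5-exo closure) can also drain material. The fallback uses known chemistry and runs from 22 back to 27. Protodesilylation of 22 (K2CO3, MeOH) gives the terminal alkyne F1. Its lithium acetylide (n-BuLi, THF, −78 °C) is added to the sodium phenoxide of 2-hydroxy-4,6-bis(methoxymethoxy)benzaldehyde F2, which is made from commercial 2,4,6-trihydroxybenzaldehyde because its two non-chelated hydroxyls take MOMCl/i-Pr2NEt selectively. The adduct is propargylic alcohol F3, a pair of carbinol epimers, and MnO2 oxidises it to ynone 27. The two bonds to ring A are then made one at a time from a preformed phenol aldehyde.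

**Step 11.** Migration of the C2 aryl group instead of the fused ring carbon, simple dehydrogenation, or acid-induced opening of the flavanone with erosion of enantiopurity may compete; the pivalates may also be partly lost. The fallback runs from 17 back to 19 and replaces the oxidative aryl shift by a Wolff ring contraction. Kinetic enolisation of 17 (LiHMDS, −78 °C) and trifluoroacetylation (CF3CO2CH2CF3) give F4. Detrifluoroacetylative diazo transfer (MsN3, Et3N) gives α-diazo ketone F5, and irradiation in methanol contracts the ring through the ketene to the methyl ester. Whatever cis ester F6 forms is equilibrated with DBU to trans ester 19. In this manifold only the fused ring carbon can migrate.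

**Step 10.** Enantioselectivity may be insufficient on this 8-acyloxy chromone, the catalyst may be reduced to zerovalent palladium, which would then insert into the C–Br bond, or 11 may protodeboronate. The fallback runs from 16 and 11 back to 17. The addition is run without chiral ligand (Pd(OCOCF3)2, 2,2'-bipyridine) to give racemic flavanone F7. F7 is resolved kinetically by asymmetric transfer hydrogenation (RuCl(p-cymene)(TsDPEN), HCO2H/Et3N), using the catalyst enantiomer that reduces the (2S)-ketone faster. That enantiomer is converted into cis-flavan-4-ol F8 and unreacted (2R)-17 is recovered. The price is half of the material.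

**Step 18.** The epoxidation is slow, so oxidation elsewhere may compete: the benzylic C2–H, the acetal C–H bonds or the electron-rich rings. The fallback runs from 29 to 31 and oxygenates C3' by an anionic instead of an electrophilic route. LDA (THF, −78 °C) removes the C3' proton, B(OMe)3 traps the anion as boronate F9, and H2O2/AcOH oxidises the C–B bond to the C3' hydroxyl of 31.

**Step 15.** Protodesilylation by adventitious water may outrun carboxylation, and the salt 23 may lose CO2 on standing. The fallback runs from 21 to 24 and replaces steps 14 and 15. Bromine–lithium exchange on 21 (n-BuLi, THF, −78 °C) followed by DMF gives aldehyde F10. Corey–Fuchs olefination (CBr4, PPh3, Et3N) gives dibromoalkene F11. Treatment with n-BuLi (2 equiv), then CO2 and cold acidification, gives 24 through the lithium acetylide.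

## Further compounds

F1 | step 16 | DBF-acetylene (5-ethynyl compound) | COc1cc([C@@H]2Oc3c(OCOC)cc(C#C)cc3[C@H]2COCOC)ccc1OCOC
F2 | step 16 | 2-hydroxy-4,6-bis(methoxymethoxy)benzaldehyde | COCOc1cc(O)c(C=O)c(OCOC)c1
F3 | step 16 | 1-[2-hydroxy-4,6-bis(methoxymethoxy)phenyl]-3-DBF-prop-2-yn-1-ol (both carbinol epimers) | COc1cc([C@@H]2Oc3c(OCOC)cc(C#CC(O)c4c(O)cc(OCOC)cc4OCOC)cc3[C@H]2COCOC)ccc1OCOC
F4 | step 11 | (2R)-6-bromo-2-[3-methoxy-4-(pivaloyloxy)phenyl]-4-oxo-3-(trifluoroacetyl)chroman-8-yl pivalate (C3 undefined) | COc1cc([C@@H]2Oc3c(OC(=O)C(C)(C)C)cc(Br)cc3C(=O)C2C(=O)C(F)(F)F)ccc1OC(=O)C(C)(C)C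
F5 | step 11 | (2S)-6-bromo-3-diazo-2-[3-methoxy-4-(pivaloyloxy)phenyl]-4-oxochroman-8-yl pivalate (same spatial arrangement at C2 as 17) | COc1cc([C@@H]2Oc3c(OC(=O)C(C)(C)C)cc(Br)cc3C(=O)C2=[N+]=[N-])ccc1OC(=O)C(C)(C)C
F6 | step 11 | methyl (2R,3S)-5-bromo-2-[3-methoxy-4-(pivaloyloxy)phenyl]-7-(pivaloyloxy)-2,3-dihydro-1-benzofuran-3-carboxylate (cis) | COc1cc([C@@H]2Oc3c(OC(=O)C(C)(C)C)cc(Br)cc3[C@@H]2C(=O)OC)ccc1OC(=O)C(C)(C)C
F7 | step 10 | racemic 6-bromo-2-[3-methoxy-4-(pivaloyloxy)phenyl]-4-oxochroman-8-yl pivalate | COc1cc(C2Oc3c(OC(=O)C(C)(C)C)cc(Br)cc3C(=O)C2)ccc1OC(=O)C(C)(C)C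
F8 | step 10 | (2S,4S)-6-bromo-4-hydroxy-2-[3-methoxy-4-(pivaloyloxy)phenyl]chroman-8-yl pivalate (cis) | COc1cc([C@H]2Oc3c(OC(=O)C(C)(C)C)cc(Br)cc3[C@@H](O)C2)ccc1OC(=O)C(C)(C)C
F9 | step 18 | 2-DBF-3-(dimethoxyboryl)-5,7-bis(methoxymethoxy)-4H-chromen-4-one | COc1cc([C@@H]2Oc3c(OCOC)cc(-c4oc5cc(OCOC)cc(OCOC)c5c(=O)c4B(OC)OC)cc3[C@H]2COCOC)ccc1OCOC
F10 | step 15 | DBF-carbaldehyde | COc1cc([C@@H]2Oc3c(OCOC)cc(C=O)cc3[C@H]2COCOC)ccc1OCOC
F11 | step 15 | 5-(2,2-dibromovinyl) derivative of the DBF core | COc1cc([C@@H]2Oc3c(OCOC)cc(C=C(Br)Br)cc3[C@H]2COCOC)ccc1OCOC
A1 | alternative 1 | methyl 2-{5-bromo-3-(tert-butyldimethylsilyloxy)-2-[(4-(tert-butyldimethylsilyloxy)-3-methoxyphenyl)methoxy]phenyl}-2-diazoacetate | COC(=O)C(=[N+]=[N-])c1cc(Br)cc(O[Si](C)(C)C(C)(C)C)c1OCc1ccc(O[Si](C)(C)C(C)(C)C)c(OC)c1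
A2 | alternative 1 | methyl (2R,3R)-5-bromo-7-(tert-butyldimethylsilyloxy)-2-[4-(tert-butyldimethylsilyloxy)-3-methoxyphenyl]-2,3-dihydro-1-benzofuran-3-carboxylate (trans) | COc1cc([C@@H]2Oc3c(O[Si](C)(C)C(C)(C)C)cc(Br)cc3[C@H]2C(=O)OC)ccc1O[Si](C)(C)C(C)(C)C
A3 | alternative 2 | trans-3-[(tert-butyldimethylsilyloxy)methyl]-2-[3-methoxy-4-(triisopropylsilyloxy)phenyl]-2,3-dihydrofuro[3,4-b]furan | COc1cc([C@@H]2Oc3cocc3[C@H]2CO[Si](C)(C)C(C)(C)C)ccc1O[Si](C(C)C)(C(C)C)C(C)C
A4 | alternative 2 | methyl propiolate | C#CC(=O)OC
A5 | alternative 2 | methyl trans-3-[(tert-butyldimethylsilyloxy)methyl]-7-hydroxy-2-[3-methoxy-4-(triisopropylsilyloxy)phenyl]-2,3-dihydro-1-benzofuran-5-carboxylate | COc1cc([C@@H]2Oc3c(O)cc(C(=O)OC)cc3[C@H]2CO[Si](C)(C)C(C)(C)C)ccc1O[Si](C(C)C)(C(C)C)C(C)C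
A6 | alternative 3 | 2-[3-(benzyloxy)-5-bromo-2-hydroxyphenyl]-1-(4-hydroxy-3-methoxyphenyl)propane-1,3-diol (C2 as required for C3 of the target; carbinol carbon either way) | Oc1c(OCc2ccccc2)cc(Br)cc1[C@H](C(O)c1ccc(O)c(OC)c1)CO
A7 | alternative 3 | 4-{2-[3-(benzyloxy)-5-bromo-2-hydroxyphenyl]-3-hydroxypropylidene}-2-methoxycyclohexa-2,5-dien-1-one (para-quinone methide) | COC1=CC(=C[C@H](CO)c2cc(Br)cc(OCc3ccccc3)c2O)C=CC1=O
A8 | alternative 3 | (2R,3S)-7-(benzyloxy)-5-bromo-2-(4-hydroxy-3-methoxyphenyl)-3-(hydroxymethyl)-2,3-dihydro-1-benzofuran (trans) | COc1cc([C@@H]2Oc3c(OCc4ccccc4)cc(Br)cc3[C@H]2CO)ccc1O
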